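- Write the balance of the substrate first: in the new flask it is the limiting reagent, smaller at 0.050 M than the reagent at 0.250 M, and what was charged stands as substrate, dissolved target or crystals.

| flask | substrate | reagent | remark | time |
|---|---|---|---|---|
| Thursday's | 0.075 M | 5 equiv | run made earlier |  |
| flask | 0.050 M | 5.00 equiv |  | 20 h |

Thursday's run (percent of the substrate charged)

| time / h | target / % | crystals / % |
|---|---|---|
| 0.500 | 5.4 | 0 |
| 0.833 | 10.2 | 0 |
| 1.50 | 17.2 | 0 |
| 3.00 | 29.4 | 2.5 |
| 6.00 | 47.7 | 21.1 |

(readings scatter by 0.5 percentage points)

- what is said of target includes crystals
- crystals is a solid; its amount is given per volume of the solution
- the analysis behind the earlier runs scatters by 0.5 percentage points, standard deviation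
- candidate steps: substrate + reagent <-> target + by-product; crystals <-> target

* amount of target and crystals together at 20 h, in percent of the substrate charged
* concentration of target in solution at 20 h, in percent of saturation

- The target column of Thursday's run includes crystals, so I subtracted them and got dissolved [target] two ways: 0.0202 M from the reading at 3.00 h and 0.0199 M from the reading at 6.00 h.
- These came from different readings, taken while total target rose from 29.4 % to 47.7 %. In percent of Thursday's charge they parted by 0.3 percentage points, and a reading scatters by 0.5 points, so I trusted them.
- Their mean, 0.0201 M, I called the dissolved ceiling: a reading of the [target] in Thursday's run while crystals grew, so a level during growth and not the saturation concentration itself.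
- In the new flask that ceiling was 40.1 % of the charge, so my balance counted any total above this share as crystals, as an estimate.
- The forecast gave 64 % for the total, range 60 % to 68 %, and 100 % of saturation, range 97 % to 103 %, concluding that “crystals are present at 20 h and the solution is saturated”. Its total stood 24 points above my share, and that margin was what I watched.
- The new flask gave 68.5 % for the total and 102 % of saturation; both forecasts held within tolerance, though the total came out higher than the top of the forecast's range. The solution in this flask had already stood at 105 % of saturation at 10.0 h. Put through the balance, the ceiling left 28.4 % of the charge as crystals at 20.0 h, and the flask held 31.8 %.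

    substrate + reagent ⇌ target + by-product (K = 0.360, k = 0.330 M⁻¹ h⁻¹)
    crystals ⇌ target, rate k2*(cs2 - [target]) while solid is left; crystals form when [target] > cs2 (solubility = 18.0 mM, k = 1.70 h⁻¹)

- A neighbour flask, like this one but charged with 0.013 M of substrate, had its ceiling higher than its charge, so the balance gave no crystals at any conversion. Computed, that neighbour held 0 % crystals and 33.0 % target at 20.0 h.

(All runs were generated by integration for an exercise, noise included.)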